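**Plan**
- Retrosynthetic cuts: first the C3 acetal back from the aldehyde, then the C1'–C6' bond of the 2,4-dihydroxyphenyl ring, which unfolds that ring into the chain C2–C1'H2–C2'(=O)–C3'H2–C4'(=O)–C5'H=C6'H–OMe. Further cuts: C2'–C3' (enolate acylation), C1'–C2' (carboxylation of a 2-methyl group), C3–CHO (formylation), O1–C2 and C3–C3a of the furan (propargyl ether rearrangement), C7–prenyl (ortho-metalation).
- Enabling feature: the resorcinol ring carries oxygen on the alternate carbons C2' and C4' and is bonded to benzofuran C2 through C1'. It is therefore a folded 3,5-dioxo aldehyde (triketide) chain, and its C1' is acidified by both the C2' carbonyl and the benzofuran.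
- Forward order: the purchased benzene ring is prenylated between its two oxygens, the furan ring is closed, C3 is formylated, the chain is grown from the 2-methyl group, the resorcinol ring is closed last, and the acetal is removed.
- Stereochemistry: the target has no stereocentre and no stereogenic double bond. The E enol ether of the chain comes from reagent 19 and disappears on aromatisation.

Key step: step 11

Remark: C1' to C6' denote the six carbons that become the resorcinol ring, C1' being the one bonded to benzofuran C2.
Remark: the benzofuran-3-yl dimethyl acetal is assumed to ionise very easily, so compounds 17 to 24 are to be worked up at pH 8 or above and purified on Et3N-deactivated silica.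

**Route**

Step 1
Reactants: 1 1,3-dimethoxybenzene; 2 1-bromo-3-methylbut-2-ene (prenyl bromide)
Product: 4 1,3-dimethoxy-2-(3-methylbut-2-enyl)benzene, via aryllithium 3 (not isolated)
Conditions: n-BuLi (1.1 equiv), THF, 0 °C to rt; then 2, −78 °C to rt
Reagents that add atoms: none
Why: Directed ortho-metalation, in which the two methoxy groups cooperatively direct lithiation to the carbon between them, followed by SN2 alkylation of the aryllithium at the primary carbon of the allylic bromide.

Step 2
Reactants: 4 1,3-dimethoxy-2-(3-methylbut-2-enyl)benzene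
Product: 5 3-methoxy-2-(3-methylbut-2-enyl)phenol
Conditions: NaSEt (2.5 equiv), DMF, 140 °C; then dilute aq. HCl, 0 °C
Reagents that add atoms: none
Why: Thiolate SN2 demethylation of an aryl methyl ether, where the two methoxy groups are equivalent and the phenoxide formed after the first cleavage should shut down the second.

Step 3
Reactants: 5 3-methoxy-2-(3-methylbut-2-enyl)phenol; 6 3-bromoprop-1-yne (propargyl bromide)
Product: 7 1-methoxy-2-(3-methylbut-2-enyl)-3-(prop-2-ynyloxy)benzene
Conditions: K2CO3, acetone, reflux
Reagents that add atoms: none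
Why: Williamson ether synthesis of the phenoxide with a primary propargylic bromide.

Step 4
Reactants: 7 1-methoxy-2-(3-methylbut-2-enyl)-3-(prop-2-ynyloxy)benzene
Product: 9 6-methoxy-2-methyl-7-(3-methylbut-2-enyl)benzofuran, via allenylphenol 8 (not isolated)
Conditions: CsF (2 equiv), PhNEt2, 200–215 °C
Reagents that add atoms: none
Why: Aromatic propargyl Claisen rearrangement to the only free ortho carbon should give allenylphenol 8, whose fluoride-generated phenoxide adds to the central allene carbon and closes the furan ring as the 2-methylbenzofuran rather than the 2H-chromene formed without base.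

Step 5
Reactants: 9 6-methoxy-2-methyl-7-(3-methylbut-2-enyl)benzofuran
Product: 11 6-methoxy-2-methyl-7-(3-methylbut-2-enyl)benzofuran-3-carbaldehyde, via iminium chloride 10 (not isolated)
Conditions: POCl3 (1.5 equiv), DMF, 0 to 40 °C; then aq. NaOH to pH 9, 0 °C
Reagents that add atoms: N,N-dimethylformamide, CN(C)C=O; water, O
Why: Vilsmeier–Haack formylation at C3, the β-carbon of the furan enol ether and the usual site of attack in 2-alkylbenzofurans, with a chloroiminium electrophile mild enough to leave the trisubstituted alkene alone.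

Step 6
Reactants: 11 6-methoxy-2-methyl-7-(3-methylbut-2-enyl)benzofuran-3-carbaldehyde
Product: 12 (E)-N-tert-butyl-1-[6-methoxy-2-methyl-7-(3-methylbut-2-enyl)benzofuran-3-yl]methanimine
Conditions: t-BuNH2 (5 equiv), MgSO4, CH2Cl2, rt to 40 °C
Reagents that add atoms: tert-butylamine, CC(C)(C)N
Why: Imine condensation of an aldehyde without α-hydrogen with a hindered primary amine, driven by removal of water and giving the E aldimine.

Step 7
Reactants: 12 (E)-N-tert-butyl-1-[6-methoxy-2-methyl-7-(3-methylbut-2-enyl)benzofuran-3-yl]methanimine; 13 dimethyl carbonate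
Product: 16 methyl 2-[3-formyl-6-methoxy-7-(3-methylbut-2-enyl)benzofuran-2-yl]acetate, via lithiated imine 14 (not isolated), via imine ester 15 (not isolated)
Conditions: LiN(i-Pr)2 (2.2 equiv), THF, −78 °C; 13 (1.2 equiv), −78 to −20 °C; then 1 M aq. HCl, THF, 0 °C to rt
Reagents that add atoms: water, O
Why: Lateral metalation through a vinylogous aza-enolate (the imine makes the 2-methyl group the γ-position of a 1-azadiene, as in ortho-tolualdehyde tert-butylimines, so the amide base should not touch the less acidic prenyl CH2), then C-acylation by the carbonate as with 2-picolyl anions, the second equivalent of base storing the product as its enolate, and acidic imine hydrolysis.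

Step 8
Reactants: 16 methyl 2-[3-formyl-6-methoxy-7-(3-methylbut-2-enyl)benzofuran-2-yl]acetate
Product: 17 methyl 2-[3-(dimethoxymethyl)-6-methoxy-7-(3-methylbut-2-enyl)benzofuran-2-yl]acetate
Conditions: HC(OMe)3 (5 equiv), MeOH, pyridinium p-toluenesulfonate (cat.), rt; then Et3N
Reagents that add atoms: trimethyl orthoformate, COC(OC)OC; methanol, CO
Why: Acid-catalysed acetalisation driven by the orthoformate as water scavenger, which removes the only electrophile that a carbanion of the later chain could reach through a six-membered ring.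

Step 9
Reactants: 17 methyl 2-[3-(dimethoxymethyl)-6-methoxy-7-(3-methylbut-2-enyl)benzofuran-2-yl]acetate
Product: 18 potassium 2-[3-(dimethoxymethyl)-6-methoxy-7-(3-methylbut-2-enyl)benzofuran-2-yl]acetate
Conditions: KOSiMe3 (1.1 equiv), THF, rt
Reagents that add atoms: potassium trimethylsilanolate, C[Si](C)(C)[O-].[K+]
Why: Anhydrous silanolate cleavage of a methyl ester gives the carboxylate salt directly, avoiding both an aqueous acidification the acetal would not survive and a free acid that could add to the neighbouring acetal.

Step 10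
Reactants: 18 potassium 2-[3-(dimethoxymethyl)-6-methoxy-7-(3-methylbut-2-enyl)benzofuran-2-yl]acetate; 19 (E)-4-methoxybut-3-en-2-one
Product: 22 (E)-1-[3-(dimethoxymethyl)-6-methoxy-7-(3-methylbut-2-enyl)benzofuran-2-yl]-6-methoxyhex-5-ene-2,4-dione, via mixed anhydride 20 (not isolated), via lithium enolate 21 (not isolated)
Conditions: t-BuCOCl (1.0 equiv), THF, −20 °C; added to 19 (3 equiv) + LiN(SiMe3)2 (3 equiv), THF, −78 °C; AcOH (3 equiv), −78 °C; then aq. NaHCO3
Reagents that add atoms: none
Why: Claisen-type C-acylation of the kinetic lithium enolate of the vinylogous ester, the established way to 6-methoxyhex-5-ene-2,4-diones from acyl chlorides, here with a mixed pivalic anhydride whose unhindered arylacetyl carbonyl is attacked and with excess enolate absorbing the acidic proton of the product.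

Step 11
Reactants: 22 (E)-1-[3-(dimethoxymethyl)-6-methoxy-7-(3-methylbut-2-enyl)benzofuran-2-yl]-6-methoxyhex-5-ene-2,4-dione
Product: 24 4-[3-(dimethoxymethyl)-6-methoxy-7-(3-methylbut-2-enyl)benzofuran-2-yl]benzene-1,3-diol, via cyclohexenedione 23 (not isolated)
Conditions: NaOMe (3 equiv), degassed MeOH (0.02 M), argon, rt to 50 °C; then aq. NaH2PO4/Na2HPO4 (pH 8)
Reagents that add atoms: none
Why: Methoxide converts 22 into its diketonate, and a small equilibrium share of the tautomeric C1' enolate (C1' lies between the C2' carbonyl and benzofuran C2) adds through carbon to C6', the β-carbon of the vinylogous ester, after which methoxide is expelled to give 23. Double enolisation of 23 to the resorcinolate is irreversible and should pull all earlier equilibria forward. The closest known reaction type is the base-mediated aldol folding of 2,4,6-triketones and 3,5-dioxo acid derivatives into resorcinols, here with the terminal carbonyl held as its enol ether so that closure is a Michael addition–elimination, as in [3+3] benzannulations on 3-alkoxy enones. The ring closes in a 6-(enolendo)-endo-trig mode and no stereocentre is formed. The selectivity needed is attack by C1' rather than by the enolate oxygen on C2' (which gives a 4-pyranone) or by C3' of a second molecule. Oxygen closure is reversible because methoxide reopens the 4-pyranone at its unsubstituted C6 whereas carbon closure ends in an arene, C3' can reach no electrophile through a ring of more than four atoms, the C3 acetal offers none, and high dilution suppresses dimers.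

Step 12
Reactants: 24 4-[3-(dimethoxymethyl)-6-methoxy-7-(3-methylbut-2-enyl)benzofuran-2-yl]benzene-1,3-diol
Product: 25 erypoegin F, 2-(2,4-dihydroxyphenyl)-6-methoxy-7-(3-methylbut-2-enyl)benzofuran-3-carbaldehyde
Conditions: pyridinium p-toluenesulfonate (cat.), acetone–H2O, rt
Reagents that add atoms: water, O
Why: Acid-catalysed acetal hydrolysis, fast because the oxocarbenium ion is stabilised by the furan oxygen, under conditions in which the prenyl group, having no ortho hydroxyl to cyclise onto, should survive.

**Compound list**
1 | 1,3-dimethoxybenzene | COc1cccc(OC)c1 | starting material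
2 | 1-bromo-3-methylbut-2-ene (prenyl bromide) | CC(C)=CCBr | starting material
3 | 2,6-dimethoxyphenyllithium | [Li]c1c(OC)cccc1OC | intermediate (not isolated)
4 | 1,3-dimethoxy-2-(3-methylbut-2-enyl)benzene | COc1cccc(OC)c1CC=C(C)C | intermediate
5 | 3-methoxy-2-(3-methylbut-2-enyl)phenol | COc1cccc(O)c1CC=C(C)C | intermediate
6 | 3-bromoprop-1-yne (propargyl bromide) | C#CCBr | starting material
7 | 1-methoxy-2-(3-methylbut-2-enyl)-3-(prop-2-ynyloxy)benzene | COc1cccc(OCC#C)c1CC=C(C)C | intermediate
8 | 3-methoxy-2-(3-methylbut-2-enyl)-6-(propa-1,2-dienyl)phenol | COc1ccc(C=C=C)c(O)c1CC=C(C)C | intermediate (not isolated)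
9 | 6-methoxy-2-methyl-7-(3-methylbut-2-enyl)benzofuran | COc1ccc2cc(C)oc2c1CC=C(C)C | intermediate
10 | N-{[6-methoxy-2-methyl-7-(3-methylbut-2-enyl)benzofuran-3-yl]methylidene}-N-methylmethanaminium chloride | C[N+](C)=Cc1c(C)oc2c(CC=C(C)C)c(OC)ccc12.[Cl-] | intermediate (not isolated)
11 | 6-methoxy-2-methyl-7-(3-methylbut-2-enyl)benzofuran-3-carbaldehyde | O=Cc1c(C)oc2c(CC=C(C)C)c(OC)ccc12 | intermediate
12 | (E)-N-tert-butyl-1-[6-methoxy-2-methyl-7-(3-methylbut-2-enyl)benzofuran-3-yl]methanimine | CC(C)(C)/N=C/c1c(C)oc2c(CC=C(C)C)c(OC)ccc12 | intermediate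
13 | dimethyl carbonate | COC(=O)OC | starting material
14 | {3-[(E)-(tert-butylimino)methyl]-6-methoxy-7-(3-methylbut-2-enyl)benzofuran-2-yl}methyllithium | [Li]Cc1oc2c(CC=C(C)C)c(OC)ccc2c1/C=N/C(C)(C)C | intermediate (not isolated)
15 | methyl 2-{3-[(E)-(tert-butylimino)methyl]-6-methoxy-7-(3-methylbut-2-enyl)benzofuran-2-yl}acetate | COC(=O)Cc1oc2c(CC=C(C)C)c(OC)ccc2c1/C=N/C(C)(C)C | intermediate (not isolated)
16 | methyl 2-[3-formyl-6-methoxy-7-(3-methylbut-2-enyl)benzofuran-2-yl]acetate | COC(=O)Cc1oc2c(CC=C(C)C)c(OC)ccc2c1C=O | intermediate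
17 | methyl 2-[3-(dimethoxymethyl)-6-methoxy-7-(3-methylbut-2-enyl)benzofuran-2-yl]acetate | COC(=O)Cc1oc2c(CC=C(C)C)c(OC)ccc2c1C(OC)OC | intermediate
18 | potassium 2-[3-(dimethoxymethyl)-6-methoxy-7-(3-methylbut-2-enyl)benzofuran-2-yl]acetate | [K+].[O-]C(=O)Cc1oc2c(CC=C(C)C)c(OC)ccc2c1C(OC)OC | intermediate
19 | (E)-4-methoxybut-3-en-2-one | CO/C=C/C(C)=O | starting material
20 | 2-[3-(dimethoxymethyl)-6-methoxy-7-(3-methylbut-2-enyl)benzofuran-2-yl]acetic 2,2-dimethylpropanoic anhydride | CC(C)(C)C(=O)OC(=O)Cc1oc2c(CC=C(C)C)c(OC)ccc2c1C(OC)OC | intermediate (not isolated)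
21 | lithium (E)-4-methoxybuta-1,3-dien-2-olate | [Li+].[O-]C(=C)/C=C/OC | intermediate (not isolated)
22 | (E)-1-[3-(dimethoxymethyl)-6-methoxy-7-(3-methylbut-2-enyl)benzofuran-2-yl]-6-methoxyhex-5-ene-2,4-dione | COC(OC)c1c(CC(=O)CC(=O)/C=C/OC)oc2c(CC=C(C)C)c(OC)ccc12 | intermediate
23 | 4-[3-(dimethoxymethyl)-6-methoxy-7-(3-methylbut-2-enyl)benzofuran-2-yl]cyclohex-5-ene-1,3-dione (racemic) | O=C1CC(=O)C=CC1c1oc2c(CC=C(C)C)c(OC)ccc2c1C(OC)OC | intermediate (not isolated)
24 | 4-[3-(dimethoxymethyl)-6-methoxy-7-(3-methylbut-2-enyl)benzofuran-2-yl]benzene-1,3-diol | COC(OC)c1c(-c2ccc(O)cc2O)oc2c(CC=C(C)C)c(OC)ccc12 | intermediate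
25 | erypoegin F, 2-(2,4-dihydroxyphenyl)-6-methoxy-7-(3-methylbut-2-enyl)benzofuran-3-carbaldehyde | COc1ccc2c(C=O)c(-c3ccc(O)cc3O)oc2c1CC=C(C)C | target

**Totals**
Total step count: 12. Longest linear sequence: 12 steps (1 to 25); compounds 2, 6, 13 and 19 are purchased.

**Steps most likely to fail**

Step 11. The diketonate may remain the resting state, so that ring closure through C1' is too slow and closure through the enol oxygen, intermolecular addition–elimination by C3' and alkoxide-induced retro-Claisen cleavage take over. The fallback turns the bond order around in a [3+3] Michael–Claisen benzannulation in which C1' is the most acidic carbon of the nucleophile. It sets out from ester 17 and enone 19. With KOt-Bu (2.2 equiv) in THF/t-BuOH, the ester enolate of 17 should add to C4 of 19 (added slowly) and lose methoxide to give methyl (E)-2-[3-(dimethoxymethyl)-6-methoxy-7-(3-methylbut-2-enyl)benzofuran-2-yl]-5-oxohex-3-enoate F1. After E-to-Z equilibration through its dienolate, the methyl ketone enolate of F1 should attack the ester carbonyl (Claisen closure of C2'–C3') to give cyclohexenedione 23, which aromatises. The fallback returns to the route at 24.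

Step 10. Proton transfer from the acidic CH2 of the acyl donor to the enolate (ketene formation and loss of the nucleophile), O-acylation and self-condensation of the regenerated enone may outrun C-acylation. The fallback replaces acylation by aldol addition and oxidation. It sets out from ester 17, which is reduced with i-Bu2AlH (CH2Cl2, −78 °C, aq. potassium sodium tartrate work-up) to 2-[3-(dimethoxymethyl)-6-methoxy-7-(3-methylbut-2-enyl)benzofuran-2-yl]acetaldehyde F2. Addition of F2 to lithium enolate 21 at −78 °C should give (E)-6-[3-(dimethoxymethyl)-6-methoxy-7-(3-methylbut-2-enyl)benzofuran-2-yl]-5-hydroxy-1-methoxyhex-1-en-3-one F3 (racemic). Oxidation of F3 with Dess–Martin periodinane buffered by NaHCO3 returns to the route at 22.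

Step 7. The ambident aza-enolate may be acylated on nitrogen or twice on carbon, or metalation may be incomplete so that the amide base consumes the carbonate. The fallback relies on coordination instead of conjugation. It sets out from aldehyde 11, which is acetalised (HC(OMe)3, MeOH, pyridinium p-toluenesulfonate) to 3-(dimethoxymethyl)-6-methoxy-2-methyl-7-(3-methylbut-2-enyl)benzofuran F4. Lateral lithiation with s-BuLi/TMEDA in THF at −78 °C, directed by precoordination to the acetal oxygens, should give {[3-(dimethoxymethyl)-6-methoxy-7-(3-methylbut-2-enyl)benzofuran-2-yl]methyl}lithium F5. Inverse addition of F5 to ClCO2Me returns to the route at 17. This is the second choice because the alkyllithium may instead abstract the benzylic–allylic proton of the prenyl group.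

**Further compounds**
F1 | step 11 | methyl (E)-2-[3-(dimethoxymethyl)-6-methoxy-7-(3-methylbut-2-enyl)benzofuran-2-yl]-5-oxohex-3-enoate (racemic) | COC(=O)C(/C=C/C(C)=O)c1oc2c(CC=C(C)C)c(OC)ccc2c1C(OC)OC
F2 | step 10 | 2-[3-(dimethoxymethyl)-6-methoxy-7-(3-methylbut-2-enyl)benzofuran-2-yl]acetaldehyde | O=CCc1oc2c(CC=C(C)C)c(OC)ccc2c1C(OC)OC
F3 | step 10 | (E)-6-[3-(dimethoxymethyl)-6-methoxy-7-(3-methylbut-2-enyl)benzofuran-2-yl]-5-hydroxy-1-methoxyhex-1-en-3-one (racemic) | CO/C=C/C(=O)CC(O)Cc1oc2c(CC=C(C)C)c(OC)ccc2c1C(OC)OC
F4 | step 7 | 3-(dimethoxymethyl)-6-methoxy-2-methyl-7-(3-methylbut-2-enyl)benzofuran | COc1ccc2c(C(OC)OC)c(C)oc2c1CC=C(C)C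
F5 | step 7 | {[3-(dimethoxymethyl)-6-methoxy-7-(3-methylbut-2-enyl)benzofuran-2-yl]methyl}lithium | [Li]Cc1oc2c(CC=C(C)C)c(OC)ccc2c1C(OC)OC
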